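The route rests on cutting the dioxane at O1–C8a. On ring A, C4a (carrying O4, para to the C7 propenol chain) sits between C5–OMe and C8a–O1, so exchanging O1 for methoxy uncovers a symmetrical sinapate 4-O-ether. The precursor is therefore the erythro arylglycerol β-ether of methyl sinapate: free benzylic hydroxyl, primary alcohol and ring C catechol masked as pivalates. Under acridinium photoredox catalysis, oxidation of ring A lets that hydroxyl displace either of the two equivalent methoxy groups, closing the dioxane in one operation with both stereocentres untouched (erythro gives cis). An auxiliary-controlled anti-aldol builds the ether; a single hydride step completes the target.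

Key step: step 8

Numbering used: benzodioxane O1, C2 (aryl), C3 (CH2OH), O4, C4a, C5 (OMe), C6, C7 (chain), C8, C8a; ring A is the benzo ring, ring C the pendant aryl; in open-chain compounds C1 is the benzylic carbinol carbon.

Assumption: the facial sense of the magnesium-catalysed anti-aldol is taken to be that of the chelated Z-enolate (the sense seen in alkylations of the same imides), which calls for the (R)-4-benzyl auxiliary; if the sense proved opposite, the (S)-auxiliary would be used instead.

Step 1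
Reactants: 1 sinapic acid
Product: 2 methyl sinapate, methyl (E)-3-(4-hydroxy-3,5-dimethoxyphenyl)prop-2-enoate
Conditions: MeOH, H2SO4 (cat.), reflux
Reagents that add atoms: methanol, CO
Why: Fischer esterification in excess methanol should esterify the cinnamic acid without touching the phenol or the E-alkene.

Step 2
Reactants: 3 (R)-4-benzyloxazolidin-2-one; 4 bromoacetyl bromide
Product: 5 (R)-4-benzyl-3-(2-bromoacetyl)oxazolidin-2-one
Conditions: n-BuLi, THF, −78 °C; then 4, −78 → 0 °C
Reagents that add atoms: none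
Why: N-acylation of the lithiated oxazolidinone occurs at the far more electrophilic acyl bromide carbon (standard preparation of an Evans imide), leaving the alkyl bromide for step 3.

Step 3
Reactants: 2 methyl sinapate; 5 (R)-4-benzyl-3-(2-bromoacetyl)oxazolidin-2-one
Product: 6 (R)-4-benzyl-3-{2-[2,6-dimethoxy-4-((E)-3-methoxy-3-oxoprop-1-enyl)phenoxy]acetyl}oxazolidin-2-one
Conditions: K2CO3, acetone, rt
Reagents that add atoms: none
Why: Williamson ether synthesis, in which the phenoxide displaces bromide from the strongly activated α-bromo imide by SN2 under conditions too mild to cleave the imide or the methyl ester.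

Step 4
Reactants: 7 5-hydroxyvanillin
Product: 8 5-formyl-3-methoxy-1,2-phenylene bis(2,2-dimethylpropanoate) (ring C aldehyde bis-pivalate)
Conditions: PivCl (2.4 equiv), Et3N, DMAP (cat.), CH2Cl2, 0 °C → rt
Reagents that add atoms: pivaloyl chloride, CC(C)(C)C(=O)Cl
Why: DMAP-catalysed acylation of both phenols gives hindered esters that make the aldehyde more electrophilic, remove the para-oxygen donation that would make the future benzylic alcohol ionisable, and raise the oxidation potential of ring C for step 8.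

Step 5
Reactants: 6 sinapate imide; 8 ring C aldehyde bis-pivalate
Product: 10 (R)-4-benzyl-3-{(2S,3S)-3-hydroxy-3-[3-methoxy-4,5-bis(pivaloyloxy)phenyl]-2-[2,6-dimethoxy-4-((E)-3-methoxy-3-oxoprop-1-enyl)phenoxy]propanoyl}oxazolidin-2-one (anti-aldol adduct), via trimethylsilyl ether 9 (not isolated)
Conditions: MgCl2 (0.2 equiv), Et3N, TMSCl, EtOAc, rt; then TFA (cat.), MeOH, rt
Reagents that add atoms: none
Why: In this Evans magnesium-halide-catalysed anti-aldol reaction, soft enolisation gives the chelated magnesium Z-enolate, which adds to the non-enolisable aryl aldehyde through a boat-like transition state; the (R)-benzyl group blocks one enolate face and so fixes C2, the anti (erythro) relationship fixes the carbinol C3, and silylation of the aldolate by TMSCl turns the catalyst over.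

Step 6
Reactants: 10 anti-aldol adduct
Product: 11 methyl (E)-3-{4-[(1S,2R)-1,3-dihydroxy-1-(3-methoxy-4,5-bis(pivaloyloxy)phenyl)propan-2-yloxy]-3,5-dimethoxyphenyl}prop-2-enoate (erythro diol)
Conditions: NaBH4, THF/H2O (4:1), 0 °C → rt
Reagents that add atoms: none
Why: Reductive cleavage of an Evans imide: borohydride in wet THF attacks the activated exocyclic imide carbonyl much faster than the conjugated methyl ester or the hindered pivalates, releasing the auxiliary and giving the primary alcohol without touching either stereocentre, which also removes the acidic α-hydrogen that could later epimerise the cis ring.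

Step 7
Reactants: 11 erythro diol
Product: 12 methyl (E)-3-{4-[(1S,2R)-1-hydroxy-1-(3-methoxy-4,5-bis(pivaloyloxy)phenyl)-3-(pivaloyloxy)propan-2-yloxy]-3,5-dimethoxyphenyl}prop-2-enoate (erythro 3-pivalate, precursor of the key step)
Conditions: PivCl (1.1 equiv), pyridine, CH2Cl2, −20 → 0 °C
Reagents that add atoms: pivaloyl chloride, CC(C)(C)C(=O)Cl
Why: Selective esterification: the bulky acyl chloride reacts with the primary hydroxyl far faster than with the secondary benzylic one, which is flanked by an aryl ring and a 2,6-disubstituted aryloxy group, so only the benzylic hydroxyl stays free as the nucleophile for step 8 (any phenol freed in step 6 would be re-esterified here).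

Step 8
Reactants: 12 erythro 3-pivalate
Product: 13 methyl (E)-3-{(2S,3R)-5-methoxy-2-[3-methoxy-4,5-bis(pivaloyloxy)phenyl]-3-(pivaloyloxymethyl)-2,3-dihydro-1,4-benzodioxin-7-yl}prop-2-enoate (cis-benzodioxane tripivalate)
Conditions: 9-mesityl-3,6-di-tert-butyl-10-phenylacridinium tetrafluoroborate (5 mol %), ClCH2CH2Cl/(CF3)2CHOH 9:1 (0.02 M), 455 nm LEDs, N2, 25 °C
Reagents that add atoms: none
Why: Proposed new method: the photoexcited acridinium should oxidise ring A, the electron-richest arene, to its radical cation; the benzylic hydroxyl then adds ipso at the methoxy-bearing carbon C8a, the cyclohexadienyl radical so formed is reduced by the acridinyl radical, and loss of methanol rearomatises ring A with the new O1–C8a bond while the catalyst is regenerated. The closest known reaction types are the acridinium-photocatalysed cation-radical-accelerated nucleophilic aromatic substitution of methoxyarenes by azoles, amines and ammonia, and intramolecular C–O cyclisations onto photochemically or anodically generated arene radical cations; displacement of methoxide by an alcohol in this manifold is the unproven element. The dioxane closes in a six-membered ortho-fused mode (addition–elimination at C8a, formally 6-exo with respect to the C8a–C8 π bond), not in the five-membered spiro mode at C4a. No stereocentre is created, and because the C–O bonds at the two carbinol carbons are never broken their configurations are retained, so the erythro ether can only give the cis-2,3-disubstituted ring. Three selectivities are needed: oxidation of ring A before ring C (secured by three alkoxy donors on ring A against two acyloxy groups on ring C), attack at a methoxy carbon and not at C4a (secured by the six-membered geometry, by the symmetry that makes both methoxy carbons identical, and by the out-of-plane C4a oxygen, which leaves C4a the least activated oxygenated carbon), and a single nucleophile (secured by the pivalate on the primary alcohol, which would otherwise close an isomeric six-membered ring). The acrylate is kept as the electron-poor methyl ester so that the alkene neither absorbs at 455 nm nor reacts as an alkene radical cation.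

Step 9
Reactants: 13 cis-benzodioxane tripivalate
Product: 14 (E)-3-[(2S,3R)-2-(3,4-dihydroxy-5-methoxyphenyl)-3-(hydroxymethyl)-5-methoxy-2,3-dihydro-1,4-benzodioxin-7-yl]prop-2-en-1-ol (CNP0174261.1)
Conditions: i-Bu2AlH (12 equiv), CH2Cl2, −78 → 0 °C; aq. KNaC4H4O6 (potassium sodium tartrate)
Reagents that add atoms: none
Why: The aluminium hydride reduces the conjugated methyl ester in 1,2-fashion to the E allylic alcohol (as in the preparation of monolignols from cinnamate esters) and reductively cleaves the three pivalates in the same pot, while the benzodioxane ethers and both stereocentres are inert to hydride.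

Compound list
1 | sinapic acid, (E)-3-(4-hydroxy-3,5-dimethoxyphenyl)prop-2-enoic acid | COc1cc(/C=C/C(=O)O)cc(OC)c1O | starting material
2 | methyl sinapate, methyl (E)-3-(4-hydroxy-3,5-dimethoxyphenyl)prop-2-enoate | COC(=O)/C=C/c1cc(OC)c(O)c(OC)c1 | intermediate
3 | (R)-4-benzyloxazolidin-2-one | O=C1N[C@H](Cc2ccccc2)CO1 | starting material
4 | bromoacetyl bromide | BrCC(=O)Br | starting material
5 | (R)-4-benzyl-3-(2-bromoacetyl)oxazolidin-2-one | O=C(CBr)N1[C@H](Cc2ccccc2)COC1=O | intermediate
6 | (R)-4-benzyl-3-{2-[2,6-dimethoxy-4-((E)-3-methoxy-3-oxoprop-1-enyl)phenoxy]acetyl}oxazolidin-2-one | COC(=O)/C=C/c1cc(OC)c(OCC(=O)N2[C@H](Cc3ccccc3)COC2=O)c(OC)c1 | intermediate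
7 | 5-hydroxyvanillin, 3,4-dihydroxy-5-methoxybenzaldehyde | COc1cc(C=O)cc(O)c1O | starting material
8 | 5-formyl-3-methoxy-1,2-phenylene bis(2,2-dimethylpropanoate) | COc1cc(C=O)cc(OC(=O)C(C)(C)C)c1OC(=O)C(C)(C)C | intermediate
9 | 3-O-trimethylsilyl ether of 10, (2S,3S) with (4R)-auxiliary | COc1cc([C@H](O[Si](C)(C)C)[C@H](Oc2c(OC)cc(/C=C/C(=O)OC)cc2OC)C(=O)N3[C@H](Cc4ccccc4)COC3=O)cc(OC(=O)C(C)(C)C)c1OC(=O)C(C)(C)C | intermediate
10 | (R)-4-benzyl-3-{(2S,3S)-3-hydroxy-3-[3-methoxy-4,5-bis(pivaloyloxy)phenyl]-2-[2,6-dimethoxy-4-((E)-3-methoxy-3-oxoprop-1-enyl)phenoxy]propanoyl}oxazolidin-2-one | COc1cc([C@H](O)[C@H](Oc2c(OC)cc(/C=C/C(=O)OC)cc2OC)C(=O)N3[C@H](Cc4ccccc4)COC3=O)cc(OC(=O)C(C)(C)C)c1OC(=O)C(C)(C)C | intermediate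
11 | methyl (E)-3-{4-[(1S,2R)-1,3-dihydroxy-1-(3-methoxy-4,5-bis(pivaloyloxy)phenyl)propan-2-yloxy]-3,5-dimethoxyphenyl}prop-2-enoate | COc1cc([C@H](O)[C@H](Oc2c(OC)cc(/C=C/C(=O)OC)cc2OC)CO)cc(OC(=O)C(C)(C)C)c1OC(=O)C(C)(C)C | intermediate
12 | methyl (E)-3-{4-[(1S,2R)-1-hydroxy-1-(3-methoxy-4,5-bis(pivaloyloxy)phenyl)-3-(pivaloyloxy)propan-2-yloxy]-3,5-dimethoxyphenyl}prop-2-enoate | COc1cc([C@H](O)[C@H](Oc2c(OC)cc(/C=C/C(=O)OC)cc2OC)COC(=O)C(C)(C)C)cc(OC(=O)C(C)(C)C)c1OC(=O)C(C)(C)C | intermediate
13 | methyl (E)-3-{(2S,3R)-5-methoxy-2-[3-methoxy-4,5-bis(pivaloyloxy)phenyl]-3-(pivaloyloxymethyl)-2,3-dihydro-1,4-benzodioxin-7-yl}prop-2-enoate | COc1cc([C@@H]2Oc3cc(/C=C/C(=O)OC)cc(OC)c3O[C@@H]2COC(=O)C(C)(C)C)cc(OC(=O)C(C)(C)C)c1OC(=O)C(C)(C)C | intermediate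
14 | (E)-3-[(2S,3R)-2-(3,4-dihydroxy-5-methoxyphenyl)-3-(hydroxymethyl)-5-methoxy-2,3-dihydro-1,4-benzodioxin-7-yl]prop-2-en-1-ol | COc1cc([C@@H]2Oc3cc(/C=C/CO)cc(OC)c3O[C@@H]2CO)cc(O)c1O | target

Total step count: 9. Longest linear sequence: 7 steps (steps 1, 3, 5, 6, 7, 8, 9).

Steps most likely to fail

Step 8. Several processes could defeat the ring closure:
- back electron transfer may outrun addition of the weakly nucleophilic alcohol to the ring A radical cation;
- addition may occur at C4a in the spiro mode, after which the aryl group migrates between the two glycerol oxygens and the regiochemistry is scrambled;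
- the acrylate may isomerise or dimerise through the radical cation.

The fallback uses known chemistry, a palladium-catalysed intramolecular aryl bromide–alcohol etherification that forms the same O1–C8a bond. It sets out from 5 and 8 and rejoins the route at 13.
- Commercial 5-bromovanillin F1 is olefinated with methyl (triphenylphosphoranylidene)acetate (toluene, 90 °C, Wittig reaction) to methyl (E)-3-(3-bromo-4-hydroxy-5-methoxyphenyl)prop-2-enoate F2.
- F2 is alkylated with 5 (K2CO3, acetone) to the bromo imide F3.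
- The magnesium-catalysed anti-aldol of step 5 with aldehyde 8 should give, through the trimethylsilyl ether F4, the bromo anti-aldol adduct F5.
- NaBH4 in THF/H2O gives the bromo erythro diol F6, and selective pivaloylation gives the bromo erythro 3-pivalate F7, which is 12 with Br in place of one ring A methoxy group.
- Pd(OAc)2, 2-(di-tert-butylphosphino)-1,1'-binaphthyl and K3PO4 in toluene at 80 °C should then couple the benzylic alkoxide with the aryl bromide, with retention at both stereocentres, to give 13.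

Step 5. The more acidic α-aryloxy imide may be trapped as an unreactive silyl ketene aminal, anti/syn control may erode, or the facial sense may be opposite to the one assumed. The fallback separates the two stereocentres: a boron-mediated Evans syn-aldol sets the aryloxy-bearing carbon, and the carbinol carbon is then corrected by oxidation and chelation-controlled reduction. It sets out from 2, 4 and 8 and rejoins at 12.
- (S)-4-Benzyloxazolidin-2-one F8 is acylated with 4 (n-BuLi, THF, −78 °C) to (S)-4-benzyl-3-(2-bromoacetyl)oxazolidin-2-one F9, which alkylates 2 (K2CO3, acetone) to the (S)-imide F10.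
- Bu2BOTf and i-Pr2NEt in CH2Cl2 at −78 → 0 °C with 8 should give the syn adduct F11, correct at C2 and epimeric at C3.
- NaBH4 in THF/H2O gives the threo diol F12, and PivCl/pyridine gives the threo 3-pivalate F13.
- Dess–Martin periodinane (NaHCO3, CH2Cl2, 0 °C) oxidises the benzylic alcohol to the α-aryloxy ketone F14.
- Zn(BH4)2 in Et2O at −20 °C, delivering hydride to the chelate between the ketone and the α-oxygen, should return the erythro alcohol 12.

Step 6. In the basic aqueous borohydride medium, retro-aldol fragmentation of the β-hydroxy imide and hydrolytic loss of the aryl pivalates may compete with reduction of the imide. The fallback masks the carbinol before the reduction and runs it without water. It sets out from 10 and rejoins at 12.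
- TESOTf and 2,6-lutidine in CH2Cl2 at −78 °C give the triethylsilyl ether F15, which cannot undergo retro-aldol cleavage.
- LiBH4 with MeOH (1 equiv) in THF at 0 °C gives the silyl-protected primary alcohol F16.
- PivCl, pyridine and DMAP give the silyl-protected 3-pivalate F17, now with no selectivity question and with any freed phenol re-esterified.
- HF·pyridine in THF at 0 °C removes the silyl group to give 12.

Further compounds
F1 | step 8 | 5-bromovanillin, 3-bromo-4-hydroxy-5-methoxybenzaldehyde | COc1cc(C=O)cc(Br)c1O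
F2 | step 8 | methyl (E)-3-(3-bromo-4-hydroxy-5-methoxyphenyl)prop-2-enoate | COC(=O)/C=C/c1cc(OC)c(O)c(Br)c1
F3 | step 8 | (R)-4-benzyl-3-{2-[2-bromo-6-methoxy-4-((E)-3-methoxy-3-oxoprop-1-enyl)phenoxy]acetyl}oxazolidin-2-one | COC(=O)/C=C/c1cc(OC)c(OCC(=O)N2[C@H](Cc3ccccc3)COC2=O)c(Br)c1
F4 | step 8 | 3-O-trimethylsilyl ether of F5, (2S,3S) with (4R)-auxiliary | COc1cc([C@H](O[Si](C)(C)C)[C@H](Oc2c(Br)cc(/C=C/C(=O)OC)cc2OC)C(=O)N3[C@H](Cc4ccccc4)COC3=O)cc(OC(=O)C(C)(C)C)c1OC(=O)C(C)(C)C
F5 | step 8 | (R)-4-benzyl-3-{(2S,3S)-2-[2-bromo-6-methoxy-4-((E)-3-methoxy-3-oxoprop-1-enyl)phenoxy]-3-hydroxy-3-[3-methoxy-4,5-bis(pivaloyloxy)phenyl]propanoyl}oxazolidin-2-one | COc1cc([C@H](O)[C@H](Oc2c(Br)cc(/C=C/C(=O)OC)cc2OC)C(=O)N3[C@H](Cc4ccccc4)COC3=O)cc(OC(=O)C(C)(C)C)c1OC(=O)C(C)(C)C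
F6 | step 8 | methyl (E)-3-{3-bromo-4-[(1S,2R)-1,3-dihydroxy-1-(3-methoxy-4,5-bis(pivaloyloxy)phenyl)propan-2-yloxy]-5-methoxyphenyl}prop-2-enoate | COc1cc([C@H](O)[C@H](Oc2c(Br)cc(/C=C/C(=O)OC)cc2OC)CO)cc(OC(=O)C(C)(C)C)c1OC(=O)C(C)(C)C
F7 | step 8 | methyl (E)-3-{3-bromo-4-[(1S,2R)-1-hydroxy-1-(3-methoxy-4,5-bis(pivaloyloxy)phenyl)-3-(pivaloyloxy)propan-2-yloxy]-5-methoxyphenyl}prop-2-enoate | COc1cc([C@H](O)[C@H](Oc2c(Br)cc(/C=C/C(=O)OC)cc2OC)COC(=O)C(C)(C)C)cc(OC(=O)C(C)(C)C)c1OC(=O)C(C)(C)C
F8 | step 5 | (S)-4-benzyloxazolidin-2-one | O=C1N[C@@H](Cc2ccccc2)CO1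
F9 | step 5 | (S)-4-benzyl-3-(2-bromoacetyl)oxazolidin-2-one | O=C(CBr)N1[C@@H](Cc2ccccc2)COC1=O
F10 | step 5 | (S)-4-benzyl-3-{2-[2,6-dimethoxy-4-((E)-3-methoxy-3-oxoprop-1-enyl)phenoxy]acetyl}oxazolidin-2-one | COC(=O)/C=C/c1cc(OC)c(OCC(=O)N2[C@@H](Cc3ccccc3)COC2=O)c(OC)c1
F11 | step 5 | (S)-4-benzyl-3-{(2S,3R)-3-hydroxy-3-[3-methoxy-4,5-bis(pivaloyloxy)phenyl]-2-[2,6-dimethoxy-4-((E)-3-methoxy-3-oxoprop-1-enyl)phenoxy]propanoyl}oxazolidin-2-one (syn adduct) | COc1cc([C@@H](O)[C@H](Oc2c(OC)cc(/C=C/C(=O)OC)cc2OC)C(=O)N3[C@@H](Cc4ccccc4)COC3=O)cc(OC(=O)C(C)(C)C)c1OC(=O)C(C)(C)C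
F12 | step 5 | methyl (E)-3-{4-[(1R,2R)-1,3-dihydroxy-1-(3-methoxy-4,5-bis(pivaloyloxy)phenyl)propan-2-yloxy]-3,5-dimethoxyphenyl}prop-2-enoate (threo diol) | COc1cc([C@@H](O)[C@H](Oc2c(OC)cc(/C=C/C(=O)OC)cc2OC)CO)cc(OC(=O)C(C)(C)C)c1OC(=O)C(C)(C)C
F13 | step 5 | methyl (E)-3-{4-[(1R,2R)-1-hydroxy-1-(3-methoxy-4,5-bis(pivaloyloxy)phenyl)-3-(pivaloyloxy)propan-2-yloxy]-3,5-dimethoxyphenyl}prop-2-enoate (threo 3-pivalate) | COc1cc([C@@H](O)[C@H](Oc2c(OC)cc(/C=C/C(=O)OC)cc2OC)COC(=O)C(C)(C)C)cc(OC(=O)C(C)(C)C)c1OC(=O)C(C)(C)C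
F14 | step 5 | methyl (E)-3-{4-[(2R)-1-(3-methoxy-4,5-bis(pivaloyloxy)phenyl)-1-oxo-3-(pivaloyloxy)propan-2-yloxy]-3,5-dimethoxyphenyl}prop-2-enoate (ketone) | COc1cc(C(=O)[C@H](Oc2c(OC)cc(/C=C/C(=O)OC)cc2OC)COC(=O)C(C)(C)C)cc(OC(=O)C(C)(C)C)c1OC(=O)C(C)(C)C
F15 | step 6 | 3-O-triethylsilyl ether of 10, (2S,3S) with (4R)-auxiliary | COc1cc([C@H](O[Si](CC)(CC)CC)[C@H](Oc2c(OC)cc(/C=C/C(=O)OC)cc2OC)C(=O)N3[C@H](Cc4ccccc4)COC3=O)cc(OC(=O)C(C)(C)C)c1OC(=O)C(C)(C)C
F16 | step 6 | methyl (E)-3-{4-[(1S,2R)-3-hydroxy-1-(3-methoxy-4,5-bis(pivaloyloxy)phenyl)-1-(triethylsilyloxy)propan-2-yloxy]-3,5-dimethoxyphenyl}prop-2-enoate | COc1cc([C@H](O[Si](CC)(CC)CC)[C@H](Oc2c(OC)cc(/C=C/C(=O)OC)cc2OC)CO)cc(OC(=O)C(C)(C)C)c1OC(=O)C(C)(C)C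
F17 | step 6 | methyl (E)-3-{4-[(1S,2R)-1-(3-methoxy-4,5-bis(pivaloyloxy)phenyl)-3-(pivaloyloxy)-1-(triethylsilyloxy)propan-2-yloxy]-3,5-dimethoxyphenyl}prop-2-enoate | COc1cc([C@H](O[Si](CC)(CC)CC)[C@H](Oc2c(OC)cc(/C=C/C(=O)OC)cc2OC)COC(=O)C(C)(C)C)cc(OC(=O)C(C)(C)C)c1OC(=O)C(C)(C)C
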